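## Structural features

The target is a cembranoid built on a 14-membered carbocycle (C1–C14). C1 and C2 are fused cis to an α-methylene-γ-butyrolactone (C15, C16, exocyclic C17, lactone oxygen on C2). A 1,2-dioxane (C8–C9–C10–C11–O–O) bridges C8 and C11 across the macrocycle, so the molecule is a bicyclo[10.2.2] system in which the C19 methyl on C8 and the hydrogen on C11 both point away from the ten-atom bridge. The stereocentres form two contiguous pairs, C1/C2 (both R) and C7/C8 (7R acetate beside the fully substituted 8S peroxide carbon), plus C11 (R), which is tied to C8 through the peroxide. The ring also holds an E C3=C4 and a Z C12=C13 trisubstituted alkene, each allylic to a C–O bond. Fragile groups are the O–O bond (reductants, Lewis acids, and base, because C11–H is α to the peroxide), the exo-methylene lactone (Michael acceptor, radical trap), the allylic C2–O bond and the Z alkene. The real difficulty is to close the 14-membered ring and then the peroxide with the right C8/C11 relationship while these groups are present; this dictates the order of the end game. The key step exploits the C1/C2 pair: the lactone C–O bond on C2 and the C1–C15 bond on the neighbouring carbon lie on the same face of the five-membered ring, which is what anti opening of a trans C1,C2-epoxide at C1 by a two-carbon enolate delivers.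

## Logic of the disconnections

35 ⇒ 34. The C11–H bond is cut, leaving a hydroxyl on C11. The C11 methine is the base-labile site of the peroxide, so it is made last and under acid. The gain is that C11 needs no earlier stereocontrol. The demand is hydride delivery to a peroxycarbenium ion from the face opposite the ten-atom bridge, without damage to the O–O bond.

34 ⇒ 33 ⇒ 31. The acetate C–O bond is cut, then both peroxide C–O bonds (O–C8, O–C11), which returns the C7,C8-epoxide, the C11 ketone and H2O2. The dioxane and the C8 centre reduce to an epoxy enone. The demand is opening at the tertiary C8 with inversion and ring closure of the hydroperoxide on the ketone. C7 is acetylated before the cation at C11 is generated, so that the C7 oxygen cannot capture it.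

31 ⇒ 30 ⇒ 27. The C11 carbonyl is taken back to the alcohol and the C15=C17 bond is cut. The exo-methylene is the most electrophilic group of the molecule and needs enolate chemistry, so it is placed after the last reduction and before the ketone and the peroxide exist. The demand is that the lactone enolate can be formed beside an epoxide and a free alkoxide.

27 ⇒ 26 ⇒ 25. The C9–C10 bond is re-drawn as an E alkene and the macrocycle is opened at C10–C11 (alkenyl iodide plus aldehyde). Closure with CrCl2 is neutral and tolerates lactone and epoxide. The gain is a linear precursor. The demands are high-dilution closure and saturation of the only 1,2-disubstituted alkene beside two trisubstituted ones.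

25 ⇒ 24 ⇒ 23 ⇒ 22 ⇒ 21 ⇒ 20. C11 is adjusted from aldehyde to silyl ether, the C9=C10 bond is cut (C10 comes from CHI3), and both epoxide C–O bonds at C7/C8 are cut back to an E allylic alcohol with its hydroxyl on C9. The C7/C8 pair then comes from a reagent-controlled epoxidation. The demand is an E-configured 2-methyl allylic alcohol.

20 ⇒ 18. The C7=C8 bond is cut (stabilised ylide on a C7 aldehyde, then 1,2-reduction, via 19). This adds C8, C9 and C19 with E geometry.

18 ⇒ 16 ⇒ 15. The C5–C6 bond is cut in the sense of a [3,3] shift (via 17), which moves the alkene from C3=C4 back to C4=C5 and leaves a C3 carbinol; the C3–C4 bond is then cut (isopropenyl addition). The E trisubstituted C3=C4 alkene and C4–C7 arise from an aldehyde without any carbanion at C5 or C6. The demands are E selectivity in the chair transition state and no epimerisation of C2 at the aldehyde stage.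

15 ⇒ 14 ⇒ 13. C3 is returned from aldehyde to PMB ether; only protecting-group and oxidation-state changes.

13 ⇒ 10 + 11. The C1–C15 bond and the O–C16 bond are cut. The lactone ring and both ring-fusion centres reduce to one trans epoxide and an acetate ester. The demand is attack at C1, not C2, with clean inversion.

10 ⇒ 9 ⇒ 8. The PMB ether and both epoxide C–O bonds are cut back to an E allylic alcohol. The absolute configuration of C1 and C2 comes from one catalytic asymmetric epoxidation.

8 ⇒ 7 ⇒ 5 + 6. The E C1=C2 alkene is taken back to an alkyne and the C14–C1 bond is cut (allylic bromide plus terminal alkyne). The skipped diene is reached without a β,γ-unsaturated carbonyl intermediate.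

5 ⇒ 4 ⇒ 3 ⇒ 2 ⇒ 1. The bromide is returned to the ester, the C12–C20 bond is cut (methyl cuprate on an ynoate) and then the C13–C14 bond (acylation of an acetylide). The Z C12=C13 geometry follows from syn carbometalation, and the two ends of the four-carbon unit differ in oxidation state from the start, so no diol has to be differentiated.

## Other disconnections considered

Alternative 1: The cut goes through both C–O bonds of the dioxane and, read backwards, joins C8 to C11: the peroxyhemiketal A1 (the same compound as 34) comes from the bicyclo[10.2.0] cyclobutanol A2 and O2. In the forward step Co(acac)2 and O2 turn the tertiary cyclobutanol into an oxygen-centred radical, the strained C8–C11 bond breaks to give the C11 ketone and a tertiary C8 radical, O2 is trapped at C8 and the peroxide closes on the ketone. In its favour: one neutral, aerobic step makes the dioxane, the C11 carbonyl and the 14-membered ring; no H2O2 or acid touches the molecule; the C7 acetate can already be in place, so the free β-hydroxy hydroperoxide stage (33) is avoided. Against it: C8 is planar at the radical stage, so its configuration relative to C7 rests only on the facial bias of the ring. The cleavage must also take C8–C11 and not C10–C11. Carbon and peroxyl radicals have to coexist with the exo-methylene lactone and two alkenes carrying allylic hydrogens. A2 itself needs a stereocontrolled cyclobutane synthesis beside a quaternary C8 and a Z alkene. Comparison: the last step to the target is the same in both plans (equal). Alternative 1 is better in step economy of the peroxide installation (one step against two) and in mildness. It is weaker on structure, because the chosen plan fixes C8 by a stereospecific inversion of a Sharpless epoxide, and weaker on total count, because of the route to A2.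

Alternative 2: The cut is the C3–C4 bond, formed as an alkyne: the cycloalkyne A3 comes from the seco diyne A4. In the forward step Mo(≡CC6H4OMe)(OSiPh3)3 metathesises the two methyl-capped alkynes with loss of but-2-yne. In its favour: alkyne metathesis closes 14-membered rings dependably, leaves alkenes, epoxide, silyl ether and ester alone, and creates neither a stereocentre nor an E/Z question at the closure. C9–C10 is saturated from the start, so no selective alkene reduction is needed; on this point it is better than steps 20 and 21 of the chosen plan. Against it: A3 as drawn has no C18 methyl. The alkyne must therefore be converted to the E trisubstituted alkene by trans-hydrometalation with the metal on C4 followed by methylation, whereas the propargylic C2 hydroxyl directs the metal to C3. The free propargylic hydroxyl may need protection during metathesis. The C1/C2 pair must be set by separate asymmetric chemistry and lactonised later. The C11 silyl ether centre is superfluous if the peroxide is closed through the ketone and has the wrong sense for a displacement. Comparison: mechanistically its ring closure is the more dependable one. Structurally it leaves more to do after closure (methyl group, alkene geometry, lactone, methylene). In step economy it is about equal: it saves the iodo-olefination and the diimide step but adds hydrometalation, methylation, lactonisation and an independent synthesis of C1/C2.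

Alternative 3: The cut is the C2–H bond together with O–C16: the cis lactone A5 comes from the macrocyclic C2 enone ester A6, used as a mixture of C1 epimers. In the forward step RuCl2(xylbinap)(daipen) with KOtBu under H2 reduces the C2 carbonyl (C=O selective over C=C) of the faster-reacting C1 epimer while base equilibrates C1 through the enolate, and the C2 alkoxide closes on the ester. In its favour: one catalytic step sets C1, C2 and the lactone late; C1 can be introduced without stereocontrol; the PMB removal and C3 oxidation of the chosen plan disappear. Against it: C1 must epimerise faster than the ketone is reduced, yet under KOtBu the γ-positions of the enone (C5, C18) and the ester α-carbon compete for deprotonation, which invites deconjugation or condensation. The catalyst must override the conformational bias of a 14-membered ring that already holds three stereocentres. Whether the cis or the trans pair is favoured in such a ring cannot be predicted. A6 needs its own macrocyclisation. Comparison: it is better in step economy around C1/C2, and equal in that both plans take their chirality from a catalyst. It is weaker on mechanism, because the chosen plan is stereospecific (a trans epoxide opened with inversion can only give the cis lactone) where the alternative is at best stereoselective.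

Key step: step 9

Remark on the chemistry: cembrane numbering is used throughout (C1 carries C15, C2 the lactone oxygen); carbinol centres that are erased later (C3 in 16–17, C11 in 26–30, C15 in 28–29) are carried as epimer mixtures, and the C2 descriptor reads S while C15 is saturated and R once C15 is sp2, with no change in space.

Step 1
Reactants: 1 tert-butyl(dimethyl)(prop-2-yn-1-yloxy)silane
Product: 2 ethyl 4-{[tert-butyl(dimethyl)silyl]oxy}but-2-ynoate
Conditions: nBuLi, THF, −78 °C; ClCO2Et, −78 → −20 °C
Reagents that add atoms: ethyl chloroformate, CCOC(Cl)=O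
Why: C-acylation of a lithium acetylide with a chloroformate; it adds C14 at the ester level and activates the alkyne for conjugate addition.

Step 2
Reactants: 2 ethyl 4-(TBSO)but-2-ynoate
Product: 3 ethyl (2Z)-4-{[tert-butyl(dimethyl)silyl]oxy}-3-methylbut-2-enoate
Conditions: Me2CuLi (from MeLi, CuI), THF, −78 °C; MeOH, −78 °C
Reagents that add atoms: lithium dimethylcuprate, [Li+].C[Cu-]C
Why: Syn carbocupration of an ynoate (conjugate addition of a Gilman cuprate) and protonation of the alkenylcopper with retention put methyl and hydrogen cis, so C11 (CH2OTBS) and C14 (ester) are cis, the Z C12=C13 geometry; quenching at −78 °C should prevent equilibration through the allenoate.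

Step 3
Reactants: 3 ethyl (2Z)-4-(TBSO)-3-methylbut-2-enoate
Product: 4 (2Z)-4-{[tert-butyl(dimethyl)silyl]oxy}-3-methylbut-2-en-1-ol
Conditions: iBu2AlH, CH2Cl2, −78 °C
Reagents that add atoms: none
Why: 1,2-Reduction of an enoate by an aluminium hydride; the alkene geometry and the silyl ether are not touched.

Step 4
Reactants: 4 (2Z)-4-(TBSO)-3-methylbut-2-en-1-ol
Product: 5 {[(2Z)-4-bromo-2-methylbut-2-en-1-yl]oxy}(tert-butyl)dimethylsilane
Conditions: CBr4, PPh3, CH2Cl2, 0 °C
Reagents that add atoms: tetrabromomethane, BrC(Br)(Br)Br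
Why: Appel bromination of a primary allylic alcohol under neutral conditions, which should keep the Z geometry and the silyl ether.

Step 5
Reactants: 5 (Z)-allylic bromide; 6 prop-2-yn-1-ol
Product: 7 (5Z)-7-{[tert-butyl(dimethyl)silyl]oxy}-6-methylhept-5-en-2-yn-1-ol
Conditions: CuI (10 mol%), K2CO3, Bu4NI (10 mol%), DMF, rt
Reagents that add atoms: none
Why: Copper-mediated alkylation of a terminal alkyne by an allylic halide (copper acetylide coupling), forming C14–C1; attack should occur at the primary carbon because the SN2′ terminus (C12) is fully substituted, and the free propargylic hydroxyl is tolerated.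

Step 6
Reactants: 7 (5Z)-7-(TBSO)-6-methylhept-5-en-2-yn-1-ol
Product: 8 (2E,5Z)-7-{[tert-butyl(dimethyl)silyl]oxy}-6-methylhepta-2,5-dien-1-ol
Conditions: NaAlH2(OCH2CH2OMe)2, THF, 0 °C
Reagents that add atoms: none
Why: Hydroxyl-directed trans-hydroalumination of a propargylic alcohol and protonolysis give the E allylic alcohol; the isolated Z alkene has no directing group and should stay.

Step 7
Reactants: 8 (2E,5Z)-7-(TBSO)-6-methylhepta-2,5-dien-1-ol
Product: 9 [(2R,3R)-3-[(2Z)-4-{[tert-butyl(dimethyl)silyl]oxy}-3-methylbut-2-en-1-yl]oxiran-2-yl]methanol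
Conditions: Ti(OiPr)4 (cat.), D-(−)-diethyl tartrate (cat.), tBuOOH, 4 Å MS, CH2Cl2, −20 °C
Reagents that add atoms: tert-butyl hydroperoxide, CC(C)(C)OO
Why: Sharpless asymmetric epoxidation; only the alkene of the allylic alcohol is epoxidised, and D-(−)-tartrate gives the (2R,3R) trans epoxide from an E allylic alcohol, which fixes C1 and C2 in the absolute sense.

Step 8
Reactants: 9 (2R,3R)-epoxy alcohol
Product: 10 tert-butyl{[(2Z)-4-[(2R,3R)-3-{[(4-methoxybenzyl)oxy]methyl}oxiran-2-yl]-2-methylbut-2-en-1-yl]oxy}dimethylsilane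
Conditions: NaH, 4-MeOC6H4CH2Cl, Bu4NI (cat.), THF/DMF, 0 °C
Reagents that add atoms: 4-methoxybenzyl chloride, COc1ccc(CCl)cc1
Why: Williamson etherification; in an aprotic medium at 0 °C the Payne rearrangement of the epoxy alkoxide should not compete.

Step 9
Reactants: 10 trans C1,C2-epoxide (C3 O-PMB, C11 O-TBS); 11 tert-butyl acetate
Product: 13 (4R,5S)-4-[(2Z)-4-{[tert-butyl(dimethyl)silyl]oxy}-3-methylbut-2-en-1-yl]-5-{[(4-methoxybenzyl)oxy]methyl}oxolan-2-one, via γ-hydroxy tert-butyl ester 12 (not isolated)
Conditions: LiN(iPr)2, 11, THF, −78 °C; Et2AlCl, −78 °C; then 10, THF/PhMe, −78 → −20 °C; then TsOH·H2O (cat.), PhH, rt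
Reagents that add atoms: none
Why: The lithium enolate of 11 is transmetallated to the diethylaluminium enolate, whose aluminium also activates the epoxide oxygen; the enolate carbon attacks C1 in SN2 fashion anti to the C1–O bond, forming C1–C15 and giving hydroxy ester 12 (epoxide opening by an ester enolate, the classical γ-lactone annulation). Catalytic acid then promotes 5-exo-trig attack of the C2 hydroxyl on the ester carbonyl with loss of tert-butanol, which forms O–C16 and closes the butyrolactone. C1 is set by inversion and C2 is carried over unchanged from the Sharpless epoxide, so the trans epoxide can only give the cis-4,5-disubstituted lactone, and the absolute sense comes from step 7. The selectivity needed is attack at C1 and not at C2: the C3–O bond withdraws electron density from C2 and the PMB-oxymethyl group shields it, whereas C1 carries only an unbranched CH2. A sulfonic acid in catalytic amount in an aprotic solvent is chosen for the ring closure so that the PMB and TBS ethers should survive.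

Step 10
Reactants: 13 cis lactone (C3 O-PMB)
Product: 14 (4R,5S)-4-[(2Z)-4-{[tert-butyl(dimethyl)silyl]oxy}-3-methylbut-2-en-1-yl]-5-(hydroxymethyl)oxolan-2-one
Conditions: DDQ, CH2Cl2/pH 7 buffer, 0 °C
Reagents that add atoms: none
Why: Oxidative cleavage of a 4-methoxybenzyl ether by DDQ; the silyl ether, lactone and trisubstituted alkene should be inert.

Step 11
Reactants: 14 C3 alcohol
Product: 15 (2S,3R)-3-[(2Z)-4-{[tert-butyl(dimethyl)silyl]oxy}-3-methylbut-2-en-1-yl]-5-oxooxolane-2-carbaldehyde
Conditions: Dess–Martin periodinane, CH2Cl2, 0 °C → rt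
Reagents that add atoms: none
Why: Dess–Martin oxidation of a primary alcohol under non-basic conditions, so that C2, now α to the aldehyde, should not epimerise; 15 is used without storage.

Step 12
Reactants: 15 C3 aldehyde
Product: 16 (4R,5S)-4-[(2Z)-4-{[tert-butyl(dimethyl)silyl]oxy}-3-methylbut-2-en-1-yl]-5-[(1RS)-1-hydroxy-2-methylprop-2-en-1-yl]oxolan-2-one
Conditions: CH2=C(CH3)MgBr, THF, −78 °C
Reagents that add atoms: isopropenylmagnesium bromide, CC(=C)[Mg]Br
Why: Grignard addition to an aldehyde, which at −78 °C should be much faster than attack on the lactone or enolisation; the new C3 carbinol centre is not controlled because it is erased in step 13.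

Step 13
Reactants: 16 C3 allylic alcohol (epimers)
Product: 18 (4E)-5-[(2S,3R)-3-[(2Z)-4-{[tert-butyl(dimethyl)silyl]oxy}-3-methylbut-2-en-1-yl]-5-oxooxolan-2-yl]-4-methylpent-4-enal, via allyl vinyl ether 17 (not isolated)
Conditions: Hg(OAc)2 (cat.), CH2=CHOEt, reflux; then PhMe, 110 °C, sealed tube
Reagents that add atoms: ethyl vinyl ether, C=COCC
Why: Transetherification to the allyl vinyl ether and Claisen rearrangement; the [3,3] shift forms C5–C6 and moves the alkene to C3=C4. In the chair transition state the branched C2 substituent should sit equatorial, which gives the E alkene from either carbinol epimer.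

Step 14
Reactants: 18 C7 aldehyde
Product: 20 (4R,5S)-4-[(2Z)-4-{[tert-butyl(dimethyl)silyl]oxy}-3-methylbut-2-en-1-yl]-5-[(1E,5E)-7-hydroxy-2,6-dimethylhepta-1,5-dien-1-yl]oxolan-2-one, via enal 19 (not isolated)
Conditions: Ph3P=C(CH3)CHO, PhMe, 90 °C; then MeOH, CeCl3·7H2O, NaBH4, 0 °C
Reagents that add atoms: 2-(triphenyl-λ5-phosphanylidene)propanal, CC(C=O)=P(c1ccccc1)(c1ccccc1)c1ccccc1
Why: Wittig reaction with a stabilised ylide gives the E 2-methyl enal (C7=C8), and Luche reduction takes it to the allylic alcohol by 1,2-addition without touching the lactone.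

Step 15
Reactants: 20 C9 allylic alcohol
Product: 21 (4R,5S)-4-[(2Z)-4-{[tert-butyl(dimethyl)silyl]oxy}-3-methylbut-2-en-1-yl]-5-[(1E)-4-[(2R,3R)-3-(hydroxymethyl)-3-methyloxiran-2-yl]-2-methylbut-1-en-1-yl]oxolan-2-one
Conditions: Ti(OiPr)4 (cat.), D-(−)-diethyl tartrate (cat.), tBuOOH, 4 Å MS, CH2Cl2, −20 °C
Reagents that add atoms: tert-butyl hydroperoxide, CC(C)(C)OO
Why: Sharpless asymmetric epoxidation of an E 2-methyl allylic alcohol; D-(−)-tartrate should give the (7R,8R) epoxide under reagent control, and C3=C4 and C12=C13 are not allylic alcohols (C11 is silylated) and should not react.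

Step 16
Reactants: 21 C9 epoxy alcohol
Product: 22 (2S,3R)-3-[(3E)-4-[(2S,3R)-3-[(2Z)-4-{[tert-butyl(dimethyl)silyl]oxy}-3-methylbut-2-en-1-yl]-5-oxooxolan-2-yl]-3-methylbut-3-en-1-yl]-2-methyloxirane-2-carbaldehyde
Conditions: Dess–Martin periodinane, NaHCO3, CH2Cl2, 0 °C → rt
Reagents that add atoms: none
Why: Dess–Martin oxidation, buffered to protect the epoxide; the epoxy aldehyde has no α-hydrogen (C8 is fully substituted) and cannot epimerise.

Step 17
Reactants: 22 C9 epoxy aldehyde
Product: 23 (4R,5S)-4-[(2Z)-4-{[tert-butyl(dimethyl)silyl]oxy}-3-methylbut-2-en-1-yl]-5-[(1E)-4-{(2R,3R)-3-[(E)-2-iodoethenyl]-3-methyloxiran-2-yl}-2-methylbut-1-en-1-yl]oxolan-2-one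
Conditions: CrCl2, CHI3, THF, 0 °C
Reagents that add atoms: iodoform, IC(I)I
Why: Takai iodo-olefination adds C10 as an E alkenyl iodide; the geminal dichromium reagent is aldehyde-selective and should leave the lactone, epoxide and silyl ether alone.

Step 18
Reactants: 23 alkenyl iodide (C11 O-TBS)
Product: 24 (4R,5S)-4-[(2Z)-4-hydroxy-3-methylbut-2-en-1-yl]-5-[(1E)-4-{(2R,3R)-3-[(E)-2-iodoethenyl]-3-methyloxiran-2-yl}-2-methylbut-1-en-1-yl]oxolan-2-one
Conditions: Bu4NF, AcOH, THF, 0 °C → rt
Reagents that add atoms: none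
Why: Fluoride-mediated desilylation buffered with acetic acid, so that the lactone and the epoxide should not meet a free alkoxide.

Step 19
Reactants: 24 C11 allylic alcohol
Product: 25 (2Z)-4-[(2S,3R)-2-[(1E)-4-{(2R,3R)-3-[(E)-2-iodoethenyl]-3-methyloxiran-2-yl}-2-methylbut-1-en-1-yl]-5-oxooxolan-3-yl]-2-methylbut-2-enal
Conditions: Dess–Martin periodinane, NaHCO3, CH2Cl2, 0 °C
Reagents that add atoms: none
Why: Dess–Martin oxidation to the Z enal under neutral, buffered conditions that should not isomerise the Z alkene; the enal is used at once.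

Step 20
Reactants: 25 iodo enal
Product: 26 (1R,2S,3E,7R,8R,9E,11RS,12Z)-7,8-epoxy-11-hydroxy-17-norcembra-3,9,12-trien-16,2-olide
Conditions: CrCl2, NiCl2 (cat.), DMSO/THF, rt, 0.002 M, slow addition
Reagents that add atoms: none
Why: Intramolecular Nozaki–Hiyama–Kishi coupling forms C10–C11 and the 14-membered ring; the alkenylchromium species adds only to the aldehyde (1,2) and should tolerate the lactone and epoxide. High dilution favours ring closure, and both C11 epimers are usable.

Step 21
Reactants: 26 macrocyclic dienol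
Product: 27 (1R,2S,3E,7R,8R,11RS,12Z)-7,8-epoxy-11-hydroxy-17-norcembra-3,12-dien-16,2-olide
Conditions: 2-nitrobenzenesulfonylhydrazide, Et3N, CH2Cl2, rt
Reagents that add atoms: none
Why: Diimide reduction (concerted syn transfer of H2) should take the only 1,2-disubstituted alkene (C9=C10) well before the two trisubstituted ones and cannot open the epoxide; the basic medium avoids acid-promoted attack of the C11 hydroxyl on C8.

Step 22
Reactants: 27 saturated lactone
Product: 30 (1R,2R,3E,7R,8R,11RS,12Z)-7,8-epoxy-11-hydroxycembra-3,12,15(17)-trien-16,2-olide, via Mannich base 28 (not isolated), via trimethylammonium iodide 29 (not isolated)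
Conditions: LiN(iPr)2 (2.3 equiv), THF, −78 °C; CH2=NMe2+ I−, −78 → 0 °C; then MeI, MeOH, rt; then NaHCO3 (aq), EtOAc, rt
Reagents that add atoms: N,N-dimethylmethyleneiminium iodide (Eschenmoser's salt), C=[N+](C)C.[I-]
Why: Eschenmoser methylenation: Mannich reaction of the lactone enolate (the C11 hydroxyl rides as its alkoxide), N-methylation and E1cB loss of trimethylamine; it is placed after the last reduction and before the ketone and peroxide, which would not survive enolate chemistry.

Step 23
Reactants: 30 α-methylene lactone alcohol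
Product: 31 (1R,2R,3E,7R,8R,12Z)-7,8-epoxy-11-oxocembra-3,12,15(17)-trien-16,2-olide
Conditions: Dess–Martin periodinane, NaHCO3, CH2Cl2, 0 °C
Reagents that add atoms: none
Why: Dess–Martin oxidation of the secondary allylic alcohol to the Z enone; both C11 epimers converge, and the neutral conditions should spare the epoxide and the exo-methylene lactone.

Step 24
Reactants: 31 epoxy enone
Product: 33 (1R,2R,3E,7R,8S,11R,12Z)-7,11-dihydroxy-8,11-epidioxycembra-3,12,15(17)-trien-16,2-olide, via hydroperoxy ketone 32 (not isolated)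
Conditions: H2O2 (anhydrous, ethereal), H3PMo12O40 (cat.), Et2O, rt
Reagents that add atoms: hydrogen peroxide, OO
Why: Acid-catalysed perhydrolysis of a trisubstituted epoxide: H2O2 attacks the tertiary C8 with inversion (8R epoxide carbon to 8S hydroperoxide) and C7 keeps its oxygen; the δ-hydroperoxy ketone then closes to the six-membered peroxyhemiketal by addition to the C11 carbonyl. The hemiketal hydroxyl should sit on the face away from the ten-atom bridge; without base neither the enone nor the methylene lactone is epoxidised.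

Step 25
Reactants: 33 peroxyhemiketal diol
Product: 34 (1R,2R,3E,7R,8S,11R,12Z)-7-acetoxy-8,11-epidioxy-11-hydroxycembra-3,12,15(17)-trien-16,2-olide
Conditions: Ac2O, pyridine, CH2Cl2, 0 °C
Reagents that add atoms: acetic anhydride, CC(=O)OC(C)=O
Why: Acylation of the secondary C7 hydroxyl, which should react before the tertiary hemiketal hydroxyl; capping C7 prevents its oxygen from capturing the C11 cation in step 26, and any C11 acetate formed would be reduced in the same way.

Step 26
Reactants: 34 peroxyhemiketal acetate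
Product: 35 (1R,2R,3E,7R,8S,11R,12Z)-7-acetoxy-8,11-epidioxycembra-3,12,15(17)-trien-16,2-olide (CNP0238885.6)
Conditions: Et3SiH, BF3·OEt2, CH2Cl2, −78 °C
Reagents that add atoms: none
Why: Ionic hydrogenation of a hemiketal: the Lewis acid ionises the C11–OH bond to a peroxycarbenium ion and the silane delivers hydride. C11 is a bridgehead of the bicyclo[10.2.2] system, so hydride should enter from the outer face, opposite the ten-atom bridge, which gives 11R; at −78 °C the O–O bond and the Z alkene should persist.

Compound list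

1 | tert-butyl(dimethyl)(prop-2-yn-1-yloxy)silane | C#CCO[Si](C)(C)C(C)(C)C | starting material
2 | ethyl 4-{[tert-butyl(dimethyl)silyl]oxy}but-2-ynoate | CCOC(=O)C#CCO[Si](C)(C)C(C)(C)C | intermediate
3 | ethyl (2Z)-4-{[tert-butyl(dimethyl)silyl]oxy}-3-methylbut-2-enoate | CCOC(=O)/C=C(/C)CO[Si](C)(C)C(C)(C)C | intermediate
4 | (2Z)-4-{[tert-butyl(dimethyl)silyl]oxy}-3-methylbut-2-en-1-ol | OC/C=C(/C)CO[Si](C)(C)C(C)(C)C | intermediate
5 | {[(2Z)-4-bromo-2-methylbut-2-en-1-yl]oxy}(tert-butyl)dimethylsilane | BrC/C=C(/C)CO[Si](C)(C)C(C)(C)C | intermediate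
6 | prop-2-yn-1-ol | C#CCO | starting material
7 | (5Z)-7-{[tert-butyl(dimethyl)silyl]oxy}-6-methylhept-5-en-2-yn-1-ol | OCC#CC/C=C(/C)CO[Si](C)(C)C(C)(C)C | intermediate
8 | (2E,5Z)-7-{[tert-butyl(dimethyl)silyl]oxy}-6-methylhepta-2,5-dien-1-ol | OC/C=C/C/C=C(/C)CO[Si](C)(C)C(C)(C)C | intermediate
9 | [(2R,3R)-3-[(2Z)-4-{[tert-butyl(dimethyl)silyl]oxy}-3-methylbut-2-en-1-yl]oxiran-2-yl]methanol | OC[C@H]1O[C@@H]1C/C=C(/C)CO[Si](C)(C)C(C)(C)C | intermediate
10 | tert-butyl{[(2Z)-4-[(2R,3R)-3-{[(4-methoxybenzyl)oxy]methyl}oxiran-2-yl]-2-methylbut-2-en-1-yl]oxy}dimethylsilane | COc1ccc(COC[C@H]2O[C@@H]2C/C=C(/C)CO[Si](C)(C)C(C)(C)C)cc1 | intermediate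
11 | tert-butyl acetate | CC(=O)OC(C)(C)C | starting material
12 | tert-butyl (3R,4S)-3-[(2Z)-4-{[tert-butyl(dimethyl)silyl]oxy}-3-methylbut-2-en-1-yl]-4-hydroxy-5-[(4-methoxybenzyl)oxy]pentanoate (not isolated) | CC(C)(C)OC(=O)C[C@@H](C/C=C(/C)CO[Si](C)(C)C(C)(C)C)[C@H](O)COCc1ccc(OC)cc1 | intermediate
13 | (4R,5S)-4-[(2Z)-4-{[tert-butyl(dimethyl)silyl]oxy}-3-methylbut-2-en-1-yl]-5-{[(4-methoxybenzyl)oxy]methyl}oxolan-2-one | O=C1O[C@H](COCc2ccc(OC)cc2)[C@H](C/C=C(/C)CO[Si](C)(C)C(C)(C)C)C1 | intermediate
14 | (4R,5S)-4-[(2Z)-4-{[tert-butyl(dimethyl)silyl]oxy}-3-methylbut-2-en-1-yl]-5-(hydroxymethyl)oxolan-2-one | O=C1O[C@H](CO)[C@H](C/C=C(/C)CO[Si](C)(C)C(C)(C)C)C1 | intermediate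
15 | (2S,3R)-3-[(2Z)-4-{[tert-butyl(dimethyl)silyl]oxy}-3-methylbut-2-en-1-yl]-5-oxooxolane-2-carbaldehyde | O=C1O[C@H](C=O)[C@H](C/C=C(/C)CO[Si](C)(C)C(C)(C)C)C1 | intermediate
16 | (4R,5S)-4-[(2Z)-4-{[tert-butyl(dimethyl)silyl]oxy}-3-methylbut-2-en-1-yl]-5-[(1RS)-1-hydroxy-2-methylprop-2-en-1-yl]oxolan-2-one | O=C1O[C@H](C(O)C(C)=C)[C@H](C/C=C(/C)CO[Si](C)(C)C(C)(C)C)C1 | intermediate
17 | (4R,5S)-4-[(2Z)-4-{[tert-butyl(dimethyl)silyl]oxy}-3-methylbut-2-en-1-yl]-5-[(1RS)-1-(ethenyloxy)-2-methylprop-2-en-1-yl]oxolan-2-one (not isolated) | O=C1O[C@H](C(OC=C)C(C)=C)[C@H](C/C=C(/C)CO[Si](C)(C)C(C)(C)C)C1 | intermediate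
18 | (4E)-5-[(2S,3R)-3-[(2Z)-4-{[tert-butyl(dimethyl)silyl]oxy}-3-methylbut-2-en-1-yl]-5-oxooxolan-2-yl]-4-methylpent-4-enal | O=C1O[C@H](/C=C(\C)CCC=O)[C@H](C/C=C(/C)CO[Si](C)(C)C(C)(C)C)C1 | intermediate
19 | (2E,6E)-7-[(2S,3R)-3-[(2Z)-4-{[tert-butyl(dimethyl)silyl]oxy}-3-methylbut-2-en-1-yl]-5-oxooxolan-2-yl]-2,6-dimethylhepta-2,6-dienal (not isolated) | O=C1O[C@H](/C=C(\C)CC/C=C(\C)C=O)[C@H](C/C=C(/C)CO[Si](C)(C)C(C)(C)C)C1 | intermediate
20 | (4R,5S)-4-[(2Z)-4-{[tert-butyl(dimethyl)silyl]oxy}-3-methylbut-2-en-1-yl]-5-[(1E,5E)-7-hydroxy-2,6-dimethylhepta-1,5-dien-1-yl]oxolan-2-one | O=C1O[C@H](/C=C(\C)CC/C=C(\C)CO)[C@H](C/C=C(/C)CO[Si](C)(C)C(C)(C)C)C1 | intermediate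
21 | (4R,5S)-4-[(2Z)-4-{[tert-butyl(dimethyl)silyl]oxy}-3-methylbut-2-en-1-yl]-5-[(1E)-4-[(2R,3R)-3-(hydroxymethyl)-3-methyloxiran-2-yl]-2-methylbut-1-en-1-yl]oxolan-2-one | O=C1O[C@H](/C=C(\C)CC[C@H]2O[C@]2(C)CO)[C@H](C/C=C(/C)CO[Si](C)(C)C(C)(C)C)C1 | intermediate
22 | (2S,3R)-3-[(3E)-4-[(2S,3R)-3-[(2Z)-4-{[tert-butyl(dimethyl)silyl]oxy}-3-methylbut-2-en-1-yl]-5-oxooxolan-2-yl]-3-methylbut-3-en-1-yl]-2-methyloxirane-2-carbaldehyde | O=C1O[C@H](/C=C(\C)CC[C@H]2O[C@]2(C)C=O)[C@H](C/C=C(/C)CO[Si](C)(C)C(C)(C)C)C1 | intermediate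
23 | (4R,5S)-4-[(2Z)-4-{[tert-butyl(dimethyl)silyl]oxy}-3-methylbut-2-en-1-yl]-5-[(1E)-4-{(2R,3R)-3-[(E)-2-iodoethenyl]-3-methyloxiran-2-yl}-2-methylbut-1-en-1-yl]oxolan-2-one | O=C1O[C@H](/C=C(\C)CC[C@H]2O[C@]2(C)/C=C/I)[C@H](C/C=C(/C)CO[Si](C)(C)C(C)(C)C)C1 | intermediate
24 | (4R,5S)-4-[(2Z)-4-hydroxy-3-methylbut-2-en-1-yl]-5-[(1E)-4-{(2R,3R)-3-[(E)-2-iodoethenyl]-3-methyloxiran-2-yl}-2-methylbut-1-en-1-yl]oxolan-2-one | O=C1O[C@H](/C=C(\C)CC[C@H]2O[C@]2(C)/C=C/I)[C@H](C/C=C(/C)CO)C1 | intermediate
25 | (2Z)-4-[(2S,3R)-2-[(1E)-4-{(2R,3R)-3-[(E)-2-iodoethenyl]-3-methyloxiran-2-yl}-2-methylbut-1-en-1-yl]-5-oxooxolan-3-yl]-2-methylbut-2-enal | O=C1O[C@H](/C=C(\C)CC[C@H]2O[C@]2(C)/C=C/I)[C@H](C/C=C(/C)C=O)C1 | intermediate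
26 | (1R,2S,3E,7R,8R,9E,11RS,12Z)-7,8-epoxy-11-hydroxy-17-norcembra-3,9,12-trien-16,2-olide | C1C(=O)O[C@@H]2/C=C(\C)CC[C@H]3O[C@]3(C)/C=C/C(O)/C(C)=C\C[C@H]12 | intermediate
27 | (1R,2S,3E,7R,8R,11RS,12Z)-7,8-epoxy-11-hydroxy-17-norcembra-3,12-dien-16,2-olide | C1C(=O)O[C@@H]2/C=C(\C)CC[C@H]3O[C@]3(C)CCC(O)/C(C)=C\C[C@H]12 | intermediate
28 | (1R,2S,3E,7R,8R,12Z)-17-(dimethylamino)-7,8-epoxy-11-hydroxycembra-3,12-dien-16,2-olide, C11 and C15 epimers (not isolated) | CN(C)CC1C(=O)O[C@@H]2/C=C(\C)CC[C@H]3O[C@]3(C)CCC(O)/C(C)=C\C[C@H]12 | intermediate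
29 | (1R,2S,3E,7R,8R,12Z)-7,8-epoxy-11-hydroxy-17-(trimethylammonio)cembra-3,12-dien-16,2-olide iodide, C11 and C15 epimers (not isolated) | C[N+](C)(C)CC1C(=O)O[C@@H]2/C=C(\C)CC[C@H]3O[C@]3(C)CCC(O)/C(C)=C\C[C@H]12.[I-] | intermediate
30 | (1R,2R,3E,7R,8R,11RS,12Z)-7,8-epoxy-11-hydroxycembra-3,12,15(17)-trien-16,2-olide | C=C1C(=O)O[C@@H]2/C=C(\C)CC[C@H]3O[C@]3(C)CCC(O)/C(C)=C\C[C@H]12 | intermediate
31 | (1R,2R,3E,7R,8R,12Z)-7,8-epoxy-11-oxocembra-3,12,15(17)-trien-16,2-olide | C=C1C(=O)O[C@@H]2/C=C(\C)CC[C@H]3O[C@]3(C)CCC(=O)/C(C)=C\C[C@H]12 | intermediate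
32 | (1R,2R,3E,7R,8S,12Z)-8-hydroperoxy-7-hydroxy-11-oxocembra-3,12,15(17)-trien-16,2-olide (not isolated) | C=C1C(=O)O[C@@H]2/C=C(\C)CC[C@@H](O)[C@@](C)(OO)CCC(=O)/C(C)=C\C[C@H]12 | intermediate
33 | (1R,2R,3E,7R,8S,11R,12Z)-7,11-dihydroxy-8,11-epidioxycembra-3,12,15(17)-trien-16,2-olide | C=C1C(=O)O[C@@H]2/C=C(\C)CC[C@@H](O)[C@]3(C)CC[C@@](O)(OO3)/C(C)=C\C[C@H]12 | intermediate
34 | (1R,2R,3E,7R,8S,11R,12Z)-7-acetoxy-8,11-epidioxy-11-hydroxycembra-3,12,15(17)-trien-16,2-olide | C=C1C(=O)O[C@@H]2/C=C(\C)CC[C@@H](OC(C)=O)[C@]3(C)CC[C@@](O)(OO3)/C(C)=C\C[C@H]12 | intermediate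
35 | (1R,2R,3E,7R,8S,11R,12Z)-7-acetoxy-8,11-epidioxycembra-3,12,15(17)-trien-16,2-olide (CNP0238885.6) | C=C1C(=O)O[C@@H]2/C=C(\C)CC[C@@H](OC(C)=O)[C@]3(C)CC[C@@H](OO3)/C(C)=C\C[C@H]12 | target

Total step count: 26. Longest linear sequence: 26 steps (1 → 35); 6 and 11 are bought and enter in steps 5 and 9.

Least certain steps

Key step (step 9). The most likely failure is partial opening at C2, which gives the regioisomeric lactone, because the inductive and steric bias between the two secondary epoxide carbons is real but not absolute. A second risk is loss of the primary silyl ether during the acid-promoted ring closure. Fallback, same disconnection with a different nucleophile: from 10, the diethylalkynylalane made from ethoxyacetylene (nBuLi, then Et2AlCl, PhMe, −78 → 0 °C) should open the epoxide at C1 with inversion to give the ynol ether alcohol F1. Alkynylalanes attack 2,3-epoxy ethers at the carbon remote from the ether oxygen more selectively than enolates do. Brief treatment of F1 with catalytic acid in wet CH2Cl2 adds the C2 hydroxyl across the ynol ether and hydrolyses the resulting ketene acetal, which returns to the route at 13.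

Step 13. The risk is leakage to the Z C3=C4 isomer, because the vinyl ether has only a hydrogen at the position that penalises an axial C2 substituent in the chair transition state. Fallback: from 16, the amide acetal variant of the rearrangement (CH3C(OMe)2NMe2, xylene, 140 °C), in which the dimethylamino group enforces the equatorial arrangement, gives the E dimethylamide F2. Cp2Zr(H)Cl in THF reduces this tertiary amide to the aldehyde without touching the lactone, returning at 18.

Step 20. The risk is intermolecular coupling or protodehalogenation instead of ring closure, because the alkenylchromium centre sits next to the fully substituted C8 and the ring must accommodate three alkenes and an epoxide. Fallback, closing the ring at C9=C10 instead: from 22, methylenation (Ph3P=CH2, THF, −78 °C) gives the vinyl epoxide F3. Bu4NF/AcOH gives the alcohol F4 and Dess–Martin oxidation the Z enal F5. CH2=CHMgBr at −78 °C gives the divinyl carbinol F6. Ring-closing metathesis with the second-generation Grubbs catalyst RuCl2(=CHPh)(H2IMes)(PCy3) in dilute PhMe gives the macrocycle F7 as a mixture of C9=C10 isomers. Both isomers are saturated under the conditions of step 21, so the sequence returns at 27.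

Step 21. The risks are over-reduction of a trisubstituted alkene, or slow reduction of C9=C10 because it is flanked by a quaternary carbon. After saturation there is also a risk of transannular attack of the C11 hydroxyl on C8. Fallback: from 26, silylation (Et3SiCl, imidazole, CH2Cl2) gives the ether F8 while the E alkene still holds the hydroxyl away from the epoxide. Homogeneous hydrogenation with RhCl(PPh3)3 and H2 (1 atm, PhH), a catalyst that does not hydrogenate trisubstituted alkenes at a useful rate, gives F9. Bu4NF/AcOH then returns to 27; F9 can also be carried through step 22 before desilylation if the free hydroxyl proves troublesome.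

Step 24. The risk is interference by the C11 carbonyl: its oxygen can capture the acid-activated epoxide across the ring, H2O2 can add to the carbonyl, and a molybdenum peroxo species could epoxidise C3=C4. Fallback, in which C11 is no longer a carbonyl and the O–C11 bond is made by displacement: from 31, Corey–Bakshi–Shibata reduction with the oxazaborolidine enantiomer that gives the 11R alcohol yields F10. MsCl, LiCl and 2,4,6-collidine in DMF at 0 °C convert it with inversion into the 11S chloride F11. Perhydrolysis as in step 24 gives the chloro hydroperoxide F12. Cs2CO3 in DMF at 0 °C deprotonates only the hydroperoxide, which displaces chloride 6-exo-tet with inversion to give the dioxane alcohol F13. Acetylation as in step 25 returns at 35.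

Step 26. The risks are Lewis-acid attack on the O–O bond, hydride delivery to C13 of the allylic cation, or Z to E isomerisation of C12=C13 through that cation. Fallback, which changes the cation precursor: from 33, catalytic pyridinium tosylate in CH2Cl2 closes the C7 hydroxyl onto C11 to give the bridged ketal F14, a 2,3,5-trioxabicyclo[2.2.2]octane with no free hydroxyl. Et3SiH with Me3SiOTf at −78 °C should ionise the C11–O7 bond, the more basic ether oxygen leaving, and reduce the peroxycarbenium ion to the alcohol F13. Acetylation as in step 25 returns at 35.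

Further compounds

F1 | step 9 | (2S,3R,5Z)-7-{[tert-butyl(dimethyl)silyl]oxy}-3-(ethoxyethynyl)-1-[(4-methoxybenzyl)oxy]-6-methylhept-5-en-2-ol | CCOC#C[C@@H](C/C=C(/C)CO[Si](C)(C)C(C)(C)C)[C@H](O)COCc1ccc(OC)cc1
F2 | step 13 | (4E)-5-[(2S,3R)-3-[(2Z)-4-{[tert-butyl(dimethyl)silyl]oxy}-3-methylbut-2-en-1-yl]-5-oxooxolan-2-yl]-N,N,4-trimethylpent-4-enamide | O=C1O[C@H](/C=C(\C)CCC(=O)N(C)C)[C@H](C/C=C(/C)CO[Si](C)(C)C(C)(C)C)C1
F3 | step 20 | (4R,5S)-4-[(2Z)-4-{[tert-butyl(dimethyl)silyl]oxy}-3-methylbut-2-en-1-yl]-5-[(1E)-4-[(2R,3R)-3-ethenyl-3-methyloxiran-2-yl]-2-methylbut-1-en-1-yl]oxolan-2-one | O=C1O[C@H](/C=C(\C)CC[C@H]2O[C@]2(C)C=C)[C@H](C/C=C(/C)CO[Si](C)(C)C(C)(C)C)C1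
F4 | step 20 | (4R,5S)-5-[(1E)-4-[(2R,3R)-3-ethenyl-3-methyloxiran-2-yl]-2-methylbut-1-en-1-yl]-4-[(2Z)-4-hydroxy-3-methylbut-2-en-1-yl]oxolan-2-one | O=C1O[C@H](/C=C(\C)CC[C@H]2O[C@]2(C)C=C)[C@H](C/C=C(/C)CO)C1
F5 | step 20 | (2Z)-4-[(2S,3R)-2-[(1E)-4-[(2R,3R)-3-ethenyl-3-methyloxiran-2-yl]-2-methylbut-1-en-1-yl]-5-oxooxolan-3-yl]-2-methylbut-2-enal | O=C1O[C@H](/C=C(\C)CC[C@H]2O[C@]2(C)C=C)[C@H](C/C=C(/C)C=O)C1
F6 | step 20 | (4R,5S)-5-[(1E)-4-[(2R,3R)-3-ethenyl-3-methyloxiran-2-yl]-2-methylbut-1-en-1-yl]-4-[(2Z,4RS)-4-hydroxy-3-methylhexa-2,5-dien-1-yl]oxolan-2-one | O=C1O[C@H](/C=C(\C)CC[C@H]2O[C@]2(C)C=C)[C@H](C/C=C(/C)C(O)C=C)C1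
F7 | step 20 | (1R,2S,3E,7R,8R,12Z)-7,8-epoxy-11-hydroxy-17-norcembra-3,9,12-trien-16,2-olide, mixture of C9=C10 isomers and C11 epimers | C1C(=O)O[C@@H]2/C=C(\C)CC[C@H]3O[C@]3(C)C=CC(O)/C(C)=C\C[C@H]12
F8 | step 21 | (1R,2S,3E,7R,8R,9E,11RS,12Z)-7,8-epoxy-11-[(triethylsilyl)oxy]-17-norcembra-3,9,12-trien-16,2-olide | C1C(=O)O[C@@H]2/C=C(\C)CC[C@H]3O[C@]3(C)/C=C/C(O[Si](CC)(CC)CC)/C(C)=C\C[C@H]12
F9 | step 21 | (1R,2S,3E,7R,8R,11RS,12Z)-7,8-epoxy-11-[(triethylsilyl)oxy]-17-norcembra-3,12-dien-16,2-olide | C1C(=O)O[C@@H]2/C=C(\C)CC[C@H]3O[C@]3(C)CCC(O[Si](CC)(CC)CC)/C(C)=C\C[C@H]12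
F10 | step 24 | (1R,2R,3E,7R,8R,11R,12Z)-7,8-epoxy-11-hydroxycembra-3,12,15(17)-trien-16,2-olide | C=C1C(=O)O[C@@H]2/C=C(\C)CC[C@H]3O[C@]3(C)CC[C@@H](O)/C(C)=C\C[C@H]12
F11 | step 24 | (1R,2R,3E,7R,8R,11S,12Z)-11-chloro-7,8-epoxycembra-3,12,15(17)-trien-16,2-olide | C=C1C(=O)O[C@@H]2/C=C(\C)CC[C@H]3O[C@]3(C)CC[C@H](Cl)/C(C)=C\C[C@H]12
F12 | step 24 | (1R,2R,3E,7R,8S,11S,12Z)-11-chloro-8-hydroperoxy-7-hydroxycembra-3,12,15(17)-trien-16,2-olide | C=C1C(=O)O[C@@H]2/C=C(\C)CC[C@@H](O)[C@@](C)(OO)CC[C@H](Cl)/C(C)=C\C[C@H]12
F13 | step 24 | (1R,2R,3E,7R,8S,11R,12Z)-8,11-epidioxy-7-hydroxycembra-3,12,15(17)-trien-16,2-olide | C=C1C(=O)O[C@@H]2/C=C(\C)CC[C@@H](O)[C@]3(C)CC[C@@H](OO3)/C(C)=C\C[C@H]12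
F14 | step 26 | (1R,2R,3E,7R,8S,11S,12Z)-7,11-epoxy-8,11-epidioxycembra-3,12,15(17)-trien-16,2-olide (bridged ketal) | C=C1C(=O)O[C@@H]2/C=C(\C)CC[C@@H](O4)[C@]3(C)CC[C@]4(OO3)/C(C)=C\C[C@H]12
A1 | alternative 1 | C11 peroxyhemiketal of the target (identical with 34) | C=C1C(=O)O[C@@H]2/C=C(\C)CC[C@@H](OC(C)=O)[C@]3(C)CC[C@@](O)(OO3)/C(C)=C\C[C@H]12
A2 | alternative 1 | cyclobutanol with a C8–C11 bond (cyclobutane C8–C9–C10–C11 fused to the 12-membered ring, tertiary C11 hydroxyl, C7 acetate, cis α-methylene lactone; C8 and C11 configuration left open) | C=C1C(=O)O[C@@H]2/C=C(\C)CC[C@@H](OC(C)=O)C3(C)CCC3(O)/C(C)=C\C[C@H]12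
A3 | alternative 2 | 14-membered C3–C4 cycloalkyne with C2 hydroxyl, C1 CH2CO2Me, C7,C8-epoxide and C11 O-TBS | O[C@@H]1C#CCC[C@H]2O[C@]2(C)CC[C@@H](O[Si](C)(C)C(C)(C)C)/C(C)=C\C[C@@H]1CC(=O)OC
A4 | alternative 2 | seco diyne with methyl-capped alkynes on C2 and C5 | CC#C[C@@H](O)[C@@H](CC(=O)OC)C/C=C(/C)[C@H](O[Si](C)(C)C(C)(C)C)CC[C@@]1(C)O[C@@H]1CCC#CC
A5 | alternative 3 | cis-fused saturated lactone with C7,C8-epoxide and C11 O-TBS | O=C1O[C@@H]2/C=C(\C)CC[C@H]3O[C@]3(C)CC[C@@H](O[Si](C)(C)C(C)(C)C)/C(C)=C\C[C@@H]2C1
A6 | alternative 3 | macrocyclic C2 enone with C1 CH2CO2Me (C1 epimers), C7,C8-epoxide and C11 O-TBS | COC(=O)CC1C/C=C(/C)[C@H](O[Si](C)(C)C(C)(C)C)CC[C@@]2(C)O[C@@H]2CC/C(C)=C/C1=O
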